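All runs were generated by integration with constants of no real substance; noise was put on by code.

At −25 °C the violet run stands at 47.1% left-handed product after 6.00 min, still rising from 44.6% at 5.00 min, while at 25 °C the red run, with its larger charge, stands at 62.3% after 40.0 s. Left-handed substrate is half of the charge, so the red reading, above that share, means right-handed substrate has crossed into the left-handed series.

| flask | left-handed substrate | right-handed substrate | coupling partner | temperature | remark | time |
|---|---|---|---|---|---|---|
| violet | 0.0028 M | 0.0028 M | 4 equiv | −25 °C | run made earlier |  |
| red | 0.0044 M | 0.0044 M | 4 equiv | 25 °C | run made earlier |  |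
| amber | 0.0020 M | 0.0020 M | 8 equiv | −25 °C | run made earlier |  |
| Saturday's | 0.0020 M | 0.0020 M | 4.00 equiv | −20 °C |  | 6.0 min |
| Thursday's | 0.0020 M | 0.0020 M | 4.00 equiv | 10 °C |  | 6.0 min |
| Wednesday's | 0.0020 M | 0.0020 M | 4.00 equiv | 40 °C |  | 6.0 min |
| Monday's | 0.0020 M | 0.0020 M | 4.00 equiv | 70 °C |  | 6.0 min |

violet run (percent of the left-handed substrate and right-handed substrate together charged): time / min: left-handed product / % = 0.417: 9.9; 1.33: 23.1; 2.00: 29.9; 3.00: 35.8; 5.00: 44.6; 6.00: 47.1

red run (percent of the left-handed substrate and right-handed substrate together charged): time / s: left-handed product / % = 10.0: 41.0; 12.0: 44.1; 20.0: 52.4; 30.0: 58.8; 40.0: 62.3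

amber run (percent of the left-handed substrate and right-handed substrate together charged): time / min: left-handed product / % = 0.500: 15.8; 1.50: 32.1; 3.00: 43.4; 4.00: 47.4; 6.00: 50.9

(each reading ± 0.5 percentage points)

- coupling partner is single-handed; left-handed substrate and right-handed substrate are mirror images of each other, charged as a racemate, each of them at the stated concentration
- the handed part of coupling partner does not stay in what it makes, so the products of the two hands are mirror images too

1. the flask with the highest amount of left-handed product, in percent of the left-handed substrate and right-handed substrate together charged ("all alike" if they lie within 1.5 percentage points) (Saturday's / Thursday's / Wednesday's / Monday's / all alike)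
2. final left-handed product, as a percentage of the left-handed substrate and right-handed substrate together charged, in Saturday's
3. final left-handed product, as a percentage of the left-handed substrate and right-handed substrate together charged, in Thursday's
4. final left-handed product, as a percentage of the left-handed substrate and right-handed substrate together charged, in Wednesday's
5. final left-handed product, as a percentage of the left-handed substrate and right-handed substrate together charged, in Monday's

I carry a clock, the coupling half-life: the time in which left-handed substrate halves by coupling with c(coupling partner) held at its charge, which is the pseudo-first-order picture, ln 2 divided by the rate constant and c(coupling partner). I credit each early product reading to left-handed substrate and bring it to the new flasks' c(coupling partner) of 0.00800 M. The violet run's first reading then gives 1.83 min, and the red run's first gives 8.89 s.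

A straight line of ln half-life against temperature through these two readings is a rough extrapolation. It gives 1.43 min for Saturday's, so 4.20 half-lives fit into 6.0 min, and left-handed substrate alone would yield about 47.3%. For Wednesday's the line gives 0.0697 min, and for Monday's 0.0154 min. Both are far shorter than the time allowed, so I expect those two flasks to finish, and what stands there depends on how the substrate divides between the hands. Left-handed readings do not show me that division, so I name no number for them.

The forecast commits further: Monday's gives most, with 47.5%, 68%, 79% and 83% from Saturday's to Monday's, on the ground that “yield rises with temperature”.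

The flasks give 48.4%, 61.2%, 73.8% and 65.1% in that order, so Wednesday's holds most.

    right-handed substrate ⇌ achiral form (K = 0.124, k = 2.06 s⁻¹, Ea = 71.0 kJ mol⁻¹, ΔH = −6.00 kJ mol⁻¹)
    coupling partner ⇌ dormant form (K = 0.572, k = 0.446 s⁻¹, Ea = 71.0 kJ mol⁻¹, ΔH = −67.0 kJ mol⁻¹)
    coupling partner + right-handed substrate → right-handed product (k = 10.4 M⁻¹ s⁻¹, Ea = 49.0 kJ mol⁻¹)
    coupling partner + left-handed substrate → left-handed product (k = 30.4 M⁻¹ s⁻¹, Ea = 36.0 kJ mol⁻¹)
    left-handed substrate ⇌ achiral form (K = 0.124, k = 2.06 s⁻¹, Ea = 71.0 kJ mol⁻¹, ΔH = −6.00 kJ mol⁻¹)
    (constants at 40 °C)

At 0.134 min in Wednesday's, coupling gives left-handed substrate a half-life of 0.10 min, where my clock said 0.0697 min, and gives right-handed substrate 0.29 min, which is 2.90 times as long, while at the start the forward coupling of left-handed substrate runs at 0.12 of its passing into achiral form; at 6.00 min Wednesday's holds 73.8% left-handed against 26.2% right-handed product. A repeat of Wednesday's at 65 °C has a clock of 0.0198 min, shorter than Wednesday's, and it ends with 0% of its left-handed substrate left, holding 66.6% left-handed against 33.4% right-handed product.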